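**Retrosynthetic overview**
- Manassantin B1 ⇒ O-debenzylation ⇐ two ketone reductions ⇐ double SN2 O-alkylation of the core bisphenol with an (S)-α-chloro ketone made from veratrole. Ring A is the inner ring with the free OH; ring B is the inner methoxy ring.
- Core oxolane ⇒ C2–aryl bond from a ring A arylzinc and a 2-sulfonyl oxolane (aryl enters cis to the C3 methyl, trans to the C5 aryl).
- Sulfonyl oxolane ⇒ (3R,4R,5S)-γ-lactone ⇒ (R)-butenolide (hydrogenation anti to the aryl group, then C3 epimerisation).
- Key step: enantioselective nickel-catalysed ring expansion of 2,3-dimethylcyclopropenone (from but-2-yne and difluorocarbene) by insertion of the ring B aldehyde C=O.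
- Ring order: three-membered cyclopropenone → five-membered butenolide, which is carried through as the oxolane; all four arenes come from catechol.

Assumption: the ligand enantiomer in step 10 is the one found by screening to give (R)-17; descriptors follow the SMILES given.

**Route**

Step 1
Reactants: 1 catechol
Product: 2 veratrole (1,2-dimethoxybenzene)
Conditions: MeI (2.5 equiv), K2CO3, acetone, reflux
Reagents that add atoms: iodomethane CI
Why: Williamson O-methylation (SN2) of both phenoxides; no stereocentre is involved.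

Step 2
Reactants: 2 veratrole; 3 (S)-2-chloropropanoyl chloride
Product: 4 (S)-2-chloro-1-(3,4-dimethoxyphenyl)propan-1-one
Conditions: AlCl3 (1.2 equiv), CH2Cl2, −10 → 0 °C
Reagents that add atoms: none
Why: Friedel–Crafts acylation para to one methoxy group; the α-chloro stereocentre is not touched at low temperature, so (S) is retained.

Step 3
Reactants: 1 catechol
Product: 5 guaiacol (2-methoxyphenol)
Conditions: MeI (1.0 equiv), K2CO3 (1.0 equiv), acetone, rt
Reagents that add atoms: iodomethane CI
Why: Williamson mono-methylation with one equivalent of electrophile; over-methylated material is veratrole 2 and is fed into step 2.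

Step 4
Reactants: 5 guaiacol; 6 glyoxylic acid
Product: 9 vanillin (4-hydroxy-3-methoxybenzaldehyde), via vanillylmandelic acid 7 (not isolated), via vanilloylformic acid 8 (not isolated)
Conditions: aq NaOH, 25 °C; then air, CuSO4 (cat.), aq NaOH, 95 °C; H2SO4
Reagents that add atoms: none
Why: electrophilic hydroxyalkylation of the phenoxide para to OH by glyoxylate, then copper-catalysed aerobic oxidation to the α-keto acid and decarboxylation on acidification (the standard glyoxylic acid route to vanillin).

Step 5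
Reactants: 9 vanillin
Product: 10 4-(tert-butyldimethylsilyloxy)-3-methoxybenzaldehyde
Conditions: TBSCl, imidazole, DMF, rt
Reagents that add atoms: tert-butyldimethylsilyl chloride CC(C)(C)[Si](C)(C)Cl
Why: routine O-silylation of a phenol; the silyl ether survives the organometallic, hydride and hydrogenation steps that follow.

Step 6
Reactants: 1 catechol
Product: 11 2-(benzyloxy)phenol
Conditions: BnBr (1.0 equiv), K2CO3, acetone, reflux
Reagents that add atoms: benzyl bromide BrCc1ccccc1
Why: Williamson mono-benzylation; this benzyl group masks the oxygen that ends as the free OH of ring A.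

Step 7
Reactants: 11 2-(benzyloxy)phenol
Product: 12 2-(benzyloxy)-4-bromophenol
Conditions: NBS, MeCN, −20 → 0 °C
Reagents that add atoms: N-bromosuccinimide O=C1CCC(=O)N1Br
Why: electrophilic aromatic bromination directed para to the free OH, which is a stronger donor than the benzyl ether.

Step 8
Reactants: 12 2-(benzyloxy)-4-bromophenol
Product: 13 [2-(benzyloxy)-4-bromophenoxy](tert-butyl)dimethylsilane
Conditions: TBSCl, imidazole, DMF, rt
Reagents that add atoms: tert-butyldimethylsilyl chloride CC(C)(C)[Si](C)(C)Cl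
Why: routine O-silylation; it makes the two ring A oxygens orthogonal (silyl for the arm oxygen, benzyl for the final OH).

Step 9
Reactants: 14 but-2-yne
Product: 16 2,3-dimethylcycloprop-2-en-1-one, via difluorocyclopropene 15 (not isolated)
Conditions: TMSCF3, NaI, THF, 110 °C (sealed tube); then H2O, SiO2, rt
Reagents that add atoms: (trifluoromethyl)trimethylsilane C[Si](C)(C)C(F)(F)F; water O
Why: difluorocarbene addition to the alkyne gives the gem-difluorocyclopropene, which hydrolyses readily to the aromatic cyclopropenone (carbene cyclopropenation, then hydrolysis); the volatile product is used as a stock solution.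

Step 10
Reactants: 10 4-(tert-butyldimethylsilyloxy)-3-methoxybenzaldehyde; 16 2,3-dimethylcycloprop-2-en-1-one
Product: 17 (R)-5-[4-(tert-butyldimethylsilyloxy)-3-methoxyphenyl]-3,4-dimethylfuran-2(5H)-one
Conditions: Ni(cod)2 (10 mol %), t-Bu-PHOX (12 mol %, enantiomer as required for (R)-17), toluene, 40 °C, slow addition of 16
Reagents that add atoms: none
Why: Proposed new method: enantioselective ring expansion (three- to five-membered) of a dialkylcyclopropenone by formal insertion of an aryl aldehyde C=O; zerovalent nickel adds oxidatively into the strained acyl–vinyl C–C bond of 16 to give a nickelacyclobutenone, the ligand-bound divalent nickel vinyl inserts the aldehyde carbonyl through one enantioface (this sets C5), and C(acyl)–O reductive elimination releases the butenolide and the catalyst, with no base present that could racemise the acidic C5–H; the closest known reactions are the nickel-catalysed (3+2) ring expansions of diarylcyclopropenones with ketone carbonyls and the racemic phosphine-catalysed cyclopropenone–aldehyde annulation.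

Step 11
Reactants: 17 (R)-butenolide
Product: 19 (3R,4R,5S)-5-[4-(tert-butyldimethylsilyloxy)-3-methoxyphenyl]-3,4-dimethyloxolan-2-one, via all-cis lactone 18 (not isolated)
Conditions: H2 (10 atm), 5% Rh/Al2O3, EtOAc, rt; filter; then DBU (0.5 equiv), toluene, 60 °C
Reagents that add atoms: none
Why: heterogeneous syn-hydrogenation on the face anti to the C5 aryl gives the all-cis lactone and sets C4 (methyl cis to aryl); thermodynamic α-epimerisation then moves the enolisable C3 methyl trans to the C4 methyl.

Step 12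
Reactants: 19 (3R,4R,5S)-lactone
Product: 20 (3R,4R,5S)-5-[4-(tert-butyldimethylsilyloxy)-3-methoxyphenyl]-3,4-dimethyloxolan-2-ol (anomer mixture)
Conditions: i-Bu2AlH (1.1 equiv), CH2Cl2, −78 °C
Reagents that add atoms: none
Why: partial hydride reduction of a lactone stops at the lactol because the aluminium hemiacetal is stable at −78 °C; the ring stereocentres are untouched.

Step 13
Reactants: 20 lactol
Product: 21 (3R,4R,5S)-2-(benzenesulfonyl)-5-[4-(tert-butyldimethylsilyloxy)-3-methoxyphenyl]-3,4-dimethyloxolane (C2 mixture)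
Conditions: PhSO2H, CaCl2, CH2Cl2, rt
Reagents that add atoms: benzenesulfinic acid O=S(O)c1ccccc1
Why: acid-promoted exchange of the anomeric OH for sulfinate via the oxocarbenium ion (Ley-type 2-sulfonyl cyclic ether formation); the C2 configuration is irrelevant because it ionises again in step 14.

Step 14
Reactants: 21 2-sulfonyl oxolane; 13 [2-(benzyloxy)-4-bromophenoxy](tert-butyl)dimethylsilane
Product: 24 (2S,3R,4R,5S)-2-[3-(benzyloxy)-4-(tert-butyldimethylsilyloxy)phenyl]-5-[4-(tert-butyldimethylsilyloxy)-3-methoxyphenyl]-3,4-dimethyloxolane, via aryllithium 22 (not isolated), via arylzinc bromide 23 (not isolated)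
Conditions: 13 (2 equiv), n-BuLi, THF, −78 °C; ZnBr2, −78 → 0 °C; then 21, THF, rt
Reagents that add atoms: none
Why: bromine–lithium exchange and transmetalation give the arylzinc, zinc-assisted ionisation of the sulfone gives the oxocarbenium ion, and the aryl group adds anti to the C5 aryl and syn to the C3 methyl (inside attack on the envelope), which sets C2 as (S) and gives the 2,3-cis-3,4-trans-4,5-cis ring; this sulfone/organozinc substitution is established on closely related 5-aryl-3,4-dimethyl oxolanes.

Step 15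
Reactants: 24 bis-silyl ether
Product: 25 2-(benzyloxy)-4-[(2S,3R,4R,5S)-5-(4-hydroxy-3-methoxyphenyl)-3,4-dimethyloxolan-2-yl]phenol
Conditions: Bu4NF, AcOH, THF, 0 °C → rt
Reagents that add atoms: none
Why: buffered fluoride desilylation cleaves both aryl silyl ethers and leaves the benzyl ether and the acid- and base-sensitive cis-aryl oxolane untouched.

Step 16
Reactants: 25 bisphenol; 4 (S)-2-chloro-1-(3,4-dimethoxyphenyl)propan-1-one
Product: 26 bis[(R)-α-aryloxy ketone]: the oxolane core of 25 with both phenolic oxygens carrying (R)-1-(3,4-dimethoxyphenyl)-1-oxopropan-2-yl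
Conditions: 4 (2.4 equiv), K2CO3, acetone, 40 °C
Reagents that add atoms: none
Why: double Williamson SN2 displacement at the α-chloro ketone with inversion sets both C8 centres as (R); KCl precipitates from acetone, which suppresses chloride-exchange racemisation of 4.

Step 17
Reactants: 26 bis-ketone
Product: 27 O-benzyl manassantin B1 (both carbinols R, threo)
Conditions: (R)-Me-CBS oxazaborolidine (40 mol %), BH3·SMe2, THF, −20 °C; MeOH
Reagents that add atoms: none
Why: Corey–Bakshi–Shibata reduction; the reagent-controlled hydride delivery is matched with the Felkin–Anh (polar) preference of the (R)-α-aryloxy ketones and gives both (R)-carbinols (threo arms).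

Step 18
Reactants: 27 O-benzyl manassantin B1
Product: 28 manassantin B1
Conditions: H2 (1 atm), 10% Pd/C, EtOAc, rt
Reagents that add atoms: none
Why: hydrogenolysis of the aryl benzyl ether is much faster under neutral conditions than cleavage of the benzylic alcohols or the oxolane C–O bonds, and no stereocentre is affected.

**Compound list**

1 | catechol | Oc1ccccc1O | starting material
2 | veratrole (1,2-dimethoxybenzene) | COc1ccccc1OC | intermediate
3 | (S)-2-chloropropanoyl chloride | C[C@H](Cl)C(Cl)=O | starting material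
4 | (S)-2-chloro-1-(3,4-dimethoxyphenyl)propan-1-one | COc1ccc(C(=O)[C@H](C)Cl)cc1OC | intermediate
5 | guaiacol (2-methoxyphenol) | COc1ccccc1O | intermediate
6 | glyoxylic acid | O=CC(=O)O | starting material
7 | vanillylmandelic acid, 2-hydroxy-2-(4-hydroxy-3-methoxyphenyl)acetic acid (racemic, not isolated) | COc1cc(C(O)C(=O)O)ccc1O | intermediate
8 | vanilloylformic acid, 2-(4-hydroxy-3-methoxyphenyl)-2-oxoacetic acid (not isolated) | COc1cc(C(=O)C(=O)O)ccc1O | intermediate
9 | vanillin | COc1cc(C=O)ccc1O | intermediate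
10 | 4-(tert-butyldimethylsilyloxy)-3-methoxybenzaldehyde | COc1cc(C=O)ccc1O[Si](C)(C)C(C)(C)C | intermediate
11 | 2-(benzyloxy)phenol | Oc1ccccc1OCc1ccccc1 | intermediate
12 | 2-(benzyloxy)-4-bromophenol | Oc1ccc(Br)cc1OCc1ccccc1 | intermediate
13 | [2-(benzyloxy)-4-bromophenoxy](tert-butyl)dimethylsilane | CC(C)(C)[Si](C)(C)Oc1ccc(Br)cc1OCc1ccccc1 | intermediate
14 | but-2-yne | CC#CC | starting material
15 | 3,3-difluoro-1,2-dimethylcyclopropene (not isolated) | CC1=C(C)C1(F)F | intermediate
16 | 2,3-dimethylcycloprop-2-en-1-one | CC1=C(C)C1=O | intermediate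
17 | (R)-5-[4-(tert-butyldimethylsilyloxy)-3-methoxyphenyl]-3,4-dimethylfuran-2(5H)-one | O=C1O[C@H](c2ccc(O[Si](C)(C)C(C)(C)C)c(OC)c2)C(C)=C1C | intermediate
18 | (3S,4R,5S)-5-[4-(tert-butyldimethylsilyloxy)-3-methoxyphenyl]-3,4-dimethyloxolan-2-one, all-cis (not isolated) | O=C1O[C@H](c2ccc(O[Si](C)(C)C(C)(C)C)c(OC)c2)[C@H](C)[C@@H]1C | intermediate
19 | (3R,4R,5S)-5-[4-(tert-butyldimethylsilyloxy)-3-methoxyphenyl]-3,4-dimethyloxolan-2-one (3,4-trans, 4,5-cis) | O=C1O[C@H](c2ccc(O[Si](C)(C)C(C)(C)C)c(OC)c2)[C@H](C)[C@H]1C | intermediate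
20 | (3R,4R,5S)-5-[4-(tert-butyldimethylsilyloxy)-3-methoxyphenyl]-3,4-dimethyloxolan-2-ol (anomer mixture) | OC1O[C@H](c2ccc(O[Si](C)(C)C(C)(C)C)c(OC)c2)[C@H](C)[C@H]1C | intermediate
21 | (3R,4R,5S)-2-(benzenesulfonyl)-5-[4-(tert-butyldimethylsilyloxy)-3-methoxyphenyl]-3,4-dimethyloxolane (C2 mixture) | O=S(=O)(c1ccccc1)C1O[C@H](c2ccc(O[Si](C)(C)C(C)(C)C)c(OC)c2)[C@H](C)[C@H]1C | intermediate
22 | [3-(benzyloxy)-4-(tert-butyldimethylsilyloxy)phenyl]lithium (not isolated) | [Li]c1ccc(O[Si](C)(C)C(C)(C)C)c(OCc2ccccc2)c1 | intermediate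
23 | [3-(benzyloxy)-4-(tert-butyldimethylsilyloxy)phenyl]zinc bromide (not isolated) | Br[Zn]c1ccc(O[Si](C)(C)C(C)(C)C)c(OCc2ccccc2)c1 | intermediate
24 | (2S,3R,4R,5S)-2-[3-(benzyloxy)-4-(tert-butyldimethylsilyloxy)phenyl]-5-[4-(tert-butyldimethylsilyloxy)-3-methoxyphenyl]-3,4-dimethyloxolane | CC(C)(C)[Si](C)(C)Oc1ccc([C@H]2O[C@H](c3ccc(O[Si](C)(C)C(C)(C)C)c(OC)c3)[C@H](C)[C@H]2C)cc1OCc1ccccc1 | intermediate
25 | 2-(benzyloxy)-4-[(2S,3R,4R,5S)-5-(4-hydroxy-3-methoxyphenyl)-3,4-dimethyloxolan-2-yl]phenol | Oc1ccc([C@H]2O[C@H](c3ccc(O)c(OC)c3)[C@H](C)[C@H]2C)cc1OCc1ccccc1 | intermediate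
26 | (R)-2-[2-(benzyloxy)-4-[(2S,3R,4R,5S)-5-[4-[(R)-1-(3,4-dimethoxyphenyl)-1-oxopropan-2-yl]oxy-3-methoxyphenyl]-3,4-dimethyloxolan-2-yl]phenoxy]-1-(3,4-dimethoxyphenyl)propan-1-one | COc1ccc(C(=O)[C@@H](C)Oc2ccc([C@H]3O[C@H](c4ccc(O[C@H](C)C(=O)c5ccc(OC)c(OC)c5)c(OC)c4)[C@H](C)[C@H]3C)cc2OCc6ccccc6)cc1OC | intermediate
27 | O-benzyl manassantin B1: (1R,2R)-2-[2-(benzyloxy)-4-[(2S,3R,4R,5S)-5-[4-[(1R,2R)-1-(3,4-dimethoxyphenyl)-1-hydroxypropan-2-yl]oxy-3-methoxyphenyl]-3,4-dimethyloxolan-2-yl]phenoxy]-1-(3,4-dimethoxyphenyl)propan-1-ol | COc1ccc([C@@H](O)[C@@H](C)Oc2ccc([C@H]3O[C@H](c4ccc(O[C@H](C)[C@H](O)c5ccc(OC)c(OC)c5)c(OC)c4)[C@H](C)[C@H]3C)cc2OCc6ccccc6)cc1OC | intermediate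
28 | manassantin B1 | COc1ccc([C@@H](O)[C@@H](C)Oc2ccc([C@H]3O[C@H](c4ccc(O[C@H](C)[C@H](O)c5ccc(OC)c(OC)c5)c(OC)c4)[C@H](C)[C@H]3C)cc2O)cc1OC | target

**Step count**

Total: 18 steps. Longest linear sequence: 12 steps (steps 3, 4, 5, 10, 11, 12, 13, 14, 15, 16, 17, 18, from catechol).

**Three steps most likely to fail**

Step 10 (the proposed new ring expansion) may fail through decarbonylation of 16 to but-2-yne, oligomerisation of 16, or low enantioselectivity. The fallback uses known chemistry, sets out from 10 and returns at 17. Enantioselective zinc alkynylation of 10 (propyne, Me2Zn, the ProPhenol antipode that gives the R alcohol, toluene) gives (R)-1-[4-(tert-butyldimethylsilyloxy)-3-methoxyphenyl]but-2-yn-1-ol F1. Hydroxyl-directed anti-carbomagnesiation of F1 (MeMgCl, CuI cat., THF, reflux), trapping of the vinylmagnesium with CO2 and acidic work-up then closes butenolide 17.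

Step 11 may fail because the tetrasubstituted butenolide is slow to hydrogenate, and forcing conditions risk arene reduction or loss of the benzylic lactone C–O bond; the C3 epimerisation may also stop at a mixture. The fallback builds the lactone stereocentres by C–C bond formation instead, sets out from 10 and returns at 19. Crotylboration of 10 with (Z)-crotyl-B(Ipc)2 (from (−)-Ipc2BOMe; THF, −78 °C; NaOH/H2O2) gives syn (1S,2R)-1-[4-(tert-butyldimethylsilyloxy)-3-methoxyphenyl]-2-methylbut-3-en-1-ol F2. Hydroboration–oxidation (9-BBN; NaOH/H2O2) gives (1S,2R)-1-[4-(tert-butyldimethylsilyloxy)-3-methoxyphenyl]-2-methylbutane-1,4-diol F3. Oxidative lactonisation (TEMPO, PhI(OAc)2) gives (4R,5S)-5-[4-(tert-butyldimethylsilyloxy)-3-methoxyphenyl]-4-methyloxolan-2-one F4. Enolate methylation (LiN(SiMe3)2, MeI, THF, −78 °C) anti to the C4 methyl gives 19.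

Step 14 may fail because it sets the last ring stereocentre at a hindered oxocarbenium ion with a moisture-sensitive arylzinc; incomplete ionisation, elimination to the dihydrofuran or a lower cis selectivity are the likely problems.

**Further compounds**

F1 | step 10 | (R)-1-[4-(tert-butyldimethylsilyloxy)-3-methoxyphenyl]but-2-yn-1-ol | O[C@H](c1ccc(O[Si](C)(C)C(C)(C)C)c(OC)c1)C#CC
F2 | step 11 | (1S,2R)-1-[4-(tert-butyldimethylsilyloxy)-3-methoxyphenyl]-2-methylbut-3-en-1-ol | O[C@H](c1ccc(O[Si](C)(C)C(C)(C)C)c(OC)c1)[C@H](C)C=C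
F3 | step 11 | (1S,2R)-1-[4-(tert-butyldimethylsilyloxy)-3-methoxyphenyl]-2-methylbutane-1,4-diol | O[C@H](c1ccc(O[Si](C)(C)C(C)(C)C)c(OC)c1)[C@H](C)CCO
F4 | step 11 | (4R,5S)-5-[4-(tert-butyldimethylsilyloxy)-3-methoxyphenyl]-4-methyloxolan-2-one | O=C1O[C@H](c2ccc(O[Si](C)(C)C(C)(C)C)c(OC)c2)[C@H](C)C1
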